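The numbers in the tables come from a simulation for substances that don't exist; the scatter is artificial.

**Proven turnovers.** 1310 turnovers per charged enzyme is what gamma shows: its reading of 92% target at 4.00 min, with its scatter, over its loading of 0.07 mol%. Call target made per enzyme charged, at its highest reading, the proven turnover count.

| setting | gamma | epsilon | flask |
|---|---|---|---|
| starting material | 5 mM | 5 mM | 5.0 mM |
| second substrate | 3 equiv | 3 equiv | 3.00 equiv |
| free enzyme | 0.07 mol% | 0.11 mol% | 0.05 mol% |
| remark | run made earlier | run made earlier |  |

| gamma: time / min | gamma: target / % | epsilon: time / min | epsilon: target / % |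
|---|---|---|---|
| 0.833 | 74 | 0.833 | 93 |
| 2.00 | 90 | 2.00 | 96 |
| 4.00 | 92 | 4.00 | 93 |
| 6.00 | 89 | 6.00 | 94 |

(scatter of a reading: 2 percentage points)

* factor on the rate of making target when 50% of the starting material are converted if second substrate is charged twice over
* factor on the rate when 50% of the starting material are converted if free enzyme is charged at 0.5 mol% instead

- no earlier run changes the charge of second substrate; that part of a forecast is a guess

**The curve.** Gamma's first reading, scaled to the flask's loading, gives a starting slope of 0.635 min⁻¹ as a fraction of the charge, so I expect the flask at 50% conversion near 0.787 min. That point asks 1000 turnovers of each enzyme, fewer than the proven count. I put the knee at 0.657 of the charge, where the flask has used up the proven count, near 1.03 min. Matching gamma's level would ask 1840 turnovers, more than either run shows, so I expect the flask's level between 0.657 and 92%.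

**My ratio.** I assume every turnover carries the same risk of losing the enzyme, and that rate follows live enzyme at equal conversion. At 0.5 mol% the same conversion asks 100 turnovers. On that assumption I reckon the spent share at 50% conversion below 0.763 in the flask and below 0.0763 at 0.5 mol%. So I reckon the ratio between 10.0 and 38.6, and I commit to 19.7. For second substrate no run helps, and I guess a factor near one.

**The forecast.** It gave 1.4 (1 to 2.1) and 12 (7 to 50), favouring first order in enzyme as “the normal catalytic case”.

**The result.** The simulation gives 1.02 for doubled second substrate and 20.8 for the enzyme.

    starting material + free enzyme ⇌ first complex (K = 420 M⁻¹, k = 4.90 × 10⁵ M⁻¹ s⁻¹)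
    first complex → loaded enzyme + first product (k = 730 s⁻¹)
    second substrate + loaded enzyme ⇌ second complex (K = 3300 M⁻¹, k = 2.30 × 10⁵ M⁻¹ s⁻¹)
    second complex → free enzyme + target (k = 44.0 s⁻¹)
    starting material + first product → side product (k = 2.00 M⁻¹ s⁻¹)
    second complex → spent catalyst (k = 0.0270 s⁻¹)

Second complex goes to target 1630 times for each time it goes to spent catalyst, and at the flask's loading that number gives 0.815 of the charge, while the flask holds 80.6% target and 98.9% spent catalyst at 60.0 min. At 0.5 mol% the 100 turnovers are 0.0763 of the proven count and 0.0613 of that number, and the spent share in that run at 50% conversion is 6.02%.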